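## The problem

The target is a 4→6-linked biflavanoid. The upper half is a 2,3-cis-3,4-trans-flavan-3-ol (ring A 7,8-dihydroxylated, ring B a catechol) whose C4 is bonded to C6 of the lower half, a 2,3-cis-3,4-cis-flavan-3,4-diol with a 7,8-dihydroxylated ring A and a 4-hydroxyphenyl ring B. There are six stereocentres in two triads, (2R,3R,4S) above and (2R,3R,4R) below. Within a triad the centres are neighbours: upper C4, a diarylmethine that cannot be corrected later, must be set first and can then direct C3 (trans to it) and C2 (trans to the C4 aryl, cis to O3). Between the triads lie the C4–C6 bond and a benzene ring, so the lower triad needs its own source of absolute configuration, and its all-cis arrangement is the one that additions to 2-arylchromenes and reductions of trans-dihydroflavonols do not give. The molecule carries ten hydroxyl groups, two of them in 1,2-diphenol pairs that oxidise in base and air; the benzylic C4–OH of the lower unit ionises in acid and can be hydrogenolysed, and the interflavanyl bond and both benzylic O1–C2 bonds are acid-labile. Protecting groups must therefore leave last and under neutral conditions. The feature that opens the route lies in the upper ring C: O1 sits between ring A carbon C8a and C2, and C8a is flanked by the C8 oxygen, so deleting O1 leaves a 3-arylindan-1-one whose carbonyl-bearing ring carbon is ortho to an alkoxy group and migrates readily to oxygen, while its benzylic carbon (future C4) can be made as one enantiomer by conjugate reduction of an indenone.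

## Retrosynthesis

**25 ⇒ 24.** Nine O–benzyl bonds are cut. Methyl ethers would need BBr3 and acetal or silyl groups would need acid or many extra steps, none of which the 3,4-diol and the interflavanyl bond tolerate. The forward step must be a neutral hydrogenolysis that spares the benzylic C4–OH.

**24 ⇒ 23.** Four hydrogens are removed from lower ring C, which gives the flat 3-benzyloxyflavone 23 without lower stereocentres. The all-cis triad is the signature of syn addition of hydrogen to one face of a flavonol. Enolate hydroxylation, epoxide opening or dihydroxylation on a 2-aryl chroman would all place O3 trans to the C2 aryl. Because the upper unit is too remote to bias the faces, the forward reaction must be catalyst-controlled.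

**23 ⇒ 22 ⇒ 19 + 20.** After removal of the 3-O-benzyl group, the lower pyranone is opened at O1–C2, C3–OH and C2=C3. This leaves the ortho-hydroxyacetophenone 19 and commercial 4-(benzyloxy)benzaldehyde 20. Condensation and oxidative cyclisation in one pot is the shortest known way to a flavonol. It needs base and peroxide, which is why the upper unit must be all-ether, with the lactone already gone, at that point.

**19 ⇒ 18 ⇒ 16.** The ortho phenol is re-benzylated and the acetyl group is traced back to a bromine. A Friedel–Crafts acetylation at this stage would have to choose among three alkoxy-rich rings, and a ketone introduced earlier would not survive the enolate and hydride steps on the upper unit. A bromine placed on the aldehyde at the outset is therefore carried as a silent marker of lower C4a. The forward steps are a cross-coupling with an acetyl equivalent and a chelation-directed cleavage of the one benzyl ether next to the new carbonyl.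

**16 ⇒ 14 + 15.** The bond from upper C2 to ring B is cut, which gives lactol 14 and commercial 1,2-bis(benzyloxy)benzene 15. The neighbouring option, adding an aryl metal to the lactone and reducing the resulting cation, would put hydride rather than aryl on the favoured face and lead to the 2,3-trans epimer. The forward step must be para-selective on 15 and must bring the arene in cis to O3 and trans to the C4 aryl.

**14 ⇒ 13 ⇒ 12 ⇒ 11.** The lactol is taken back to the lactone and the C3 oxygen is removed. The C3–O bond is best made on the enolate of lactone 11, where the C4 aryl shields one face. Hydroxylating at the indanone stage instead would place an α-oxygenated carbon next to the ketone and reverse the migratory preference in the oxygen insertion.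

**11 ⇒ 10.** The O1–C8a bond is cut by deleting O1, which contracts the pyranone to the indanone 10. This is the key simplification: a heterocycle with an aryl–oxygen bond becomes a carbocycle that can be assembled by carbonyl chemistry. The forward reaction must move the aryl carbon, not the methylene, to oxygen and must leave the electron-rich rings alone.

**10 ⇒ 9 ⇒ 7.** The C3–H bond is cut to give indenone 9, which comes from racemic indanone 7 by dehydrogenation. Enantioselective conjugate reduction of a β-aryl cyclic enone is more dependable than an asymmetric Nazarov cyclisation of a simple chalcone. An asymmetric reductive Heck closure would need a second halogen and would clash with the marker bromine.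

**7 ⇒ 6 ⇒ 5 ⇒ 4.** The benzyl ethers are exchanged for methyl ethers and the C3–C3a bond is cut (Nazarov cyclisation). The cyclisation needs hot strong acid, which benzyl ethers do not survive, so the ring is closed in the methyl series and the groups are exchanged on the robust racemic ketone. Cyclisation of chalcone 4 occurs para to the 3'-methoxy group and gives the 6,7-dioxygenated indanone. A Friedel–Crafts acylation of a diarylpropanoic acid would close para to the ring oxygen and give the 5,6-isomer.

**4 ⇒ 2 + 3; 2 ⇒ 1.** The enone is cut into commercial 2',3'-dimethoxyacetophenone 3 and bromo aldehyde 2, which is one bromination from commercial 2,3,4-trimethoxybenzaldehyde 1.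

## Roads not taken

Alternative 1: Lower ring A would be made last. A cationic rhodium catalyst such as [Rh(cod)2]BF4 with a bisphosphine would join the tethered diyne A1 (lower C2–C4, O1, a terminal alkyne and a boryl ynol ether) with the siloxyalkyne A2 on upper C4, forming C4a–C8a, C5–C6 and C7–C8 and closing lower ring A and ring C of A3 at once.
- Merits: it is highly convergent, needs no Friedel–Crafts regiochemistry, and differentiates the C7 and C8 oxygens. The lower triad would come from acyclic, reagent-controlled chemistry, which is better than the chosen plan at its weakest point.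
- Weak points: the O–C≡C–B unit of A1 is a push–pull alkyne without stable precedent and, like A2, is readily hydrolysed. The propargylic, doubly benzylic C4–H of A2 is acidic. The orientation in which A2 inserts decides whether the upper unit ends on C6 or C7 and is not obviously controlled. A syn,anti triol chain, C–B oxidation and desilylation are still required.
- Comparison: against its convergence and lower-unit stereocontrol, the chosen plan sets a known reaction type for every ring it closes and confines its one unprecedented step to the end, with a known fallback.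

Alternative 2: The lower O1–C2 bond would be closed on the unprotected chalcone A4 by a type 2 chalcone isomerase, which adds the 2'-phenoxide to the enone and gives the (2S)-flavanone A5.
- Merits: it works on free phenols and sets lower C2 under enzyme control, independent of the upper unit, which the chosen plan can only do with a proposed catalyst.
- Weak points: acceptance of a chalcone carrying a whole flavan on its ring A is uncertain, and A4 is an air-sensitive pyrogallol-type enone. A5 still lacks O3, and every known way to add it to a flavanone (enolate oxidation, flavanone 3-hydroxylase) puts it trans to the C2 aryl, so the all-cis diol is not reached. C2 of A5 also epimerises through ring opening in base.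
- Comparison: this road is better for C2 alone. The chosen plan sets all three lower centres in one syn addition.

Alternative 3: The upper pyran would be formed by an aminocatalytic oxa-[4+2]. Base releases an ortho-quinone methide from sulfone A6, the chiral enamine of benzyloxyacetaldehyde A7 attacks the methide carbon (C3–C4), and the phenoxide closes on the aldehyde carbon (O1–C2). The product is lactol A8, which is 14 without the bromine.
- Merits: ring C and both C3 and C4 arise in one catalytic step from achiral materials. This reaches the stage of 14 in about a third of the steps needed here and is clearly better in step economy.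
- Weak points: α-alkoxy aldehydes are sluggish and less selective enamine donors. The quinone methide is flanked by benzyloxy groups on both aryl rings. A6 needs a regioselective hydroxyalkylation of a 2,3-dioxygenated phenol and would also have to carry the marker bromine. Everything after the lactol is the same as here.
- Comparison: the chosen plan sets against the shorter road only that C4 is fixed by a conjugate reduction of a well-behaved enone, C3 by simple substrate control, and that each of its first eleven steps has a close known counterpart.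

Key step: step 8

Assumption: in steps 7 and 17 and in the oxazaborolidine fallback, the antipode of the chiral ligand or catalyst is the one that a test reaction shows to give the drawn configuration, since the sense of induction cannot be predicted with certainty for these substrates.

Step 1
Reactants: 1 2,3,4-trimethoxybenzaldehyde
Product: 2 5-bromo-2,3,4-trimethoxybenzaldehyde
Conditions: NBS, MeCN, rt
Reagents that add atoms: N-bromosuccinimide, O=C1CCC(=O)N1Br
Why: Electrophilic aromatic bromination; C5 is ortho to the 4-methoxy, para to the 2-methoxy and meta to the formyl group, so it is the one strongly activated position, and the bromine marks the carbon that becomes lower C4a.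

Step 2
Reactants: 2 5-bromo-2,3,4-trimethoxybenzaldehyde; 3 1-(2,3-dimethoxyphenyl)ethan-1-one
Product: 4 (E)-3-(5-bromo-2,3,4-trimethoxyphenyl)-1-(2,3-dimethoxyphenyl)prop-2-en-1-one
Conditions: KOH (aq.), EtOH, rt
Reagents that add atoms: none
Why: Claisen–Schmidt condensation; the aldehyde has no α-hydrogen and the aldol dehydrates to the conjugated (E)-enone.

Step 3
Reactants: 4 (E)-3-(5-bromo-2,3,4-trimethoxyphenyl)-1-(2,3-dimethoxyphenyl)prop-2-en-1-one
Product: 5 rac-3-(5-bromo-2,3,4-trimethoxyphenyl)-6,7-dimethoxy-2,3-dihydro-1H-inden-1-one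
Conditions: CF3CO2H (neat), 110 °C, sealed tube
Reagents that add atoms: none
Why: Nazarov-type cyclisation of an aryl vinyl ketone: the O-protonated enone closes onto C6' of the aroyl ring, para to the 3'-methoxy group, which gives the 6,7-dioxygenated indanone; methyl ethers and the aryl bromide withstand the hot acid that benzyl ethers would not.

Step 4
Reactants: 5 rac-3-(5-bromo-2,3,4-trimethoxyphenyl)-6,7-dimethoxy-2,3-dihydro-1H-inden-1-one
Product: 6 rac-3-(5-bromo-2,3,4-trihydroxyphenyl)-6,7-dihydroxy-2,3-dihydro-1H-inden-1-one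
Conditions: BBr3, CH2Cl2, −78 °C to rt; then H2O
Reagents that add atoms: none
Why: Lewis-acid cleavage of aryl methyl ethers; it is run on the racemic ketone so that no stereocentre is exposed to the acid.

Step 5
Reactants: 6 rac-3-(5-bromo-2,3,4-trihydroxyphenyl)-6,7-dihydroxy-2,3-dihydro-1H-inden-1-one
Product: 7 rac-6,7-bis(benzyloxy)-3-[2,3,4-tris(benzyloxy)-5-bromophenyl]-2,3-dihydro-1H-inden-1-one
Conditions: BnBr, K2CO3, DMF, 60 °C, under argon
Reagents that add atoms: benzyl bromide, BrCc1ccccc1
Why: Williamson ether synthesis; benzyl is the phenol protecting group that can leave at the end under neutral hydrogen, and carbonate is too weak a base to alkylate the ketone α-carbon.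

Step 6
Reactants: 7 rac-6,7-bis(benzyloxy)-3-[2,3,4-tris(benzyloxy)-5-bromophenyl]-2,3-dihydro-1H-inden-1-one
Product: 9 6,7-bis(benzyloxy)-3-[2,3,4-tris(benzyloxy)-5-bromophenyl]-1H-inden-1-one, via 2-phenylselanyl ketone 8 (not isolated)
Conditions: LiN(SiMe3)2, THF, −78 °C; PhSeCl; then H2O2 (30% aq.), pyridine, CH2Cl2, 0 °C to rt
Reagents that add atoms: phenylselenyl chloride, Cl[Se]c1ccccc1 (its atoms are kept only in 8)
Why: α-Selenenylation of the lithium enolate trans to the C3 aryl, then selenoxide syn-elimination through the cis C3–H; unlike quinone or radical dehydrogenations it leaves the benzylic ether methylenes alone.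

Step 7
Reactants: 9 6,7-bis(benzyloxy)-3-[2,3,4-tris(benzyloxy)-5-bromophenyl]-1H-inden-1-one
Product: 10 (3R)-6,7-bis(benzyloxy)-3-[2,3,4-tris(benzyloxy)-5-bromophenyl]-2,3-dihydro-1H-inden-1-one
Conditions: Cu(OAc)2·H2O (cat.), DTBM-SEGPHOS (cat., the antipode that gives the (3R) product), (EtO)2MeSiH, t-BuOH, toluene, 0 °C to rt
Reagents that add atoms: none
Why: Copper hydride-catalysed asymmetric conjugate reduction of a β,β-disubstituted cyclic enone; the bisphosphine-bound Cu–H adds hydride to one face of C3 and sets (3R), and the aryl bromide and benzyl ethers are inert to the copper/silane system.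

Step 8
Reactants: 10 (3R)-6,7-bis(benzyloxy)-3-[2,3,4-tris(benzyloxy)-5-bromophenyl]-2,3-dihydro-1H-inden-1-one
Product: 11 (4R)-7,8-bis(benzyloxy)-4-[2,3,4-tris(benzyloxy)-5-bromophenyl]-3,4-dihydro-2H-chromen-2-one
Conditions: mCPBA, NaHCO3, CH2Cl2, 0 °C to rt
Reagents that add atoms: 3-chloroperbenzoic acid, OOC(=O)c1cccc(Cl)c1
Why: Baeyer–Villiger oxidation: the peracid adds to the C1 carbonyl to give the peroxy hemiketal (Criegee adduct), and ring A carbon C7a, antiperiplanar to the O–O bond, shifts from carbon to oxygen as 3-chlorobenzoate leaves. The closest known reaction is the peracid oxidation of 1-indanones, 3-aryl ones included, to 3,4-dihydrocoumarins. The six-membered lactone is not closed by a cyclisation; it results from one-atom expansion of the five-membered ring, with oxygen inserted between C1 and C7a, so no ring-closure mode has to be controlled. No stereocentre is formed: C3 of 10 is β to the carbonyl, takes no part and becomes C4 of 11 unchanged (the descriptor stays R because the bromine keeps the aryl group above C4a in priority). The step needs aryl over methylene migration and ketone over arene oxidation. The migrating carbon is ortho to the C7 benzyloxy group and can carry positive charge in the transition state, whereas C2 is a primary alkyl carbon of low migratory aptitude. NaHCO3 removes the 3-chlorobenzoic acid, so the benzyl ethers and the trialkoxyphenyl ring are not exposed to acid, and the aryl ester formed is less electron-rich than the ketone. The aryl bromide and the diarylmethine are inert to the peracid.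

Step 9
Reactants: 11 (4R)-7,8-bis(benzyloxy)-4-[2,3,4-tris(benzyloxy)-5-bromophenyl]-3,4-dihydro-2H-chromen-2-one
Product: 12 (3R,4R)-7,8-bis(benzyloxy)-4-[2,3,4-tris(benzyloxy)-5-bromophenyl]-3-hydroxy-3,4-dihydro-2H-chromen-2-one
Conditions: KN(SiMe3)2, THF, −78 °C; 2-(phenylsulfonyl)-3-phenyloxaziridine; NH4Cl (aq.)
Reagents that add atoms: 2-(phenylsulfonyl)-3-phenyloxaziridine, O=S(=O)(N1OC1c1ccccc1)c1ccccc1
Why: Oxaziridine hydroxylation of the lactone enolate; the electrophile approaches the face opposite the C4 aryl, which gives the 3,4-trans alcohol (3R), and C4 itself is not deprotonated.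

Step 10
Reactants: 12 (3R,4R)-7,8-bis(benzyloxy)-4-[2,3,4-tris(benzyloxy)-5-bromophenyl]-3-hydroxy-3,4-dihydro-2H-chromen-2-one
Product: 13 (3R,4R)-3,7,8-tris(benzyloxy)-4-[2,3,4-tris(benzyloxy)-5-bromophenyl]-3,4-dihydro-2H-chromen-2-one
Conditions: BnBr, Ag2O, CH2Cl2, rt, dark
Reagents that add atoms: benzyl bromide, BrCc1ccccc1
Why: Silver oxide-mediated O-benzylation of an α-hydroxy ester, which avoids enolate formation and so keeps C3 and the aryl ester intact; a non-participating ether is wanted at C3 for step 12.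

Step 11
Reactants: 13 (3R,4R)-3,7,8-tris(benzyloxy)-4-[2,3,4-tris(benzyloxy)-5-bromophenyl]-3,4-dihydro-2H-chromen-2-one
Product: 14 (3R,4R)-3,7,8-tris(benzyloxy)-4-[2,3,4-tris(benzyloxy)-5-bromophenyl]chroman-2-ol (both C2 anomers)
Conditions: i-Bu2AlH, CH2Cl2, −78 °C; potassium sodium tartrate (aq.)
Reagents that add atoms: none
Why: Partial reduction of a lactone to the lactol; the aluminium hemiacetal is stable at −78 °C, and both anomers give the same cation in step 12.

Step 12
Reactants: 14 (3R,4R)-3,7,8-tris(benzyloxy)-4-[2,3,4-tris(benzyloxy)-5-bromophenyl]chroman-2-ol; 15 1,2-bis(benzyloxy)benzene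
Product: 16 (2R,3R,4R)-3,7,8-tris(benzyloxy)-2-[3,4-bis(benzyloxy)phenyl]-4-[2,3,4-tris(benzyloxy)-5-bromophenyl]chromane
Conditions: 15 (4 equiv), BF3·OEt2 (0.5 equiv), CH2Cl2, −78 to −40 °C
Reagents that add atoms: none
Why: Friedel–Crafts C-arylation of a lactol through its oxocarbenium ion, the reaction type of Lewis-acid C-aryl glycoside synthesis; the arene reacts para to one benzyloxy group and should enter anti to the C4 aryl and cis to the pseudo-equatorial C3 benzyloxy group (axial attack on the half-chair, the 1,2-cis and 1,3-trans preference of six-membered oxocarbenium ions), which sets (2R); the bromine and the flanking ethers keep the C4 aryl ring from capturing the cation itself.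

Step 13
Reactants: 16 (2R,3R,4R)-3,7,8-tris(benzyloxy)-2-[3,4-bis(benzyloxy)phenyl]-4-[2,3,4-tris(benzyloxy)-5-bromophenyl]chromane
Product: 18 1-{2,3,4-tris(benzyloxy)-5-[(2R,3R,4R)-3,7,8-tris(benzyloxy)-2-[3,4-bis(benzyloxy)phenyl]chroman-4-yl]phenyl}ethan-1-one, via 1-ethoxyvinyl arene 17 (not isolated)
Conditions: Bu3Sn(C(OEt)=CH2), Pd(PPh3)4 (cat.), toluene, 100 °C; then HCl (1 M aq.), THF, rt
Reagents that add atoms: tributyl(1-ethoxyvinyl)stannane, CCCC[Sn](CCCC)(CCCC)C(=C)OCC; water, O
Why: Stille coupling with an acetyl-anion equivalent and hydrolysis of the enol ether; only now, with no enolate or hydride step left on the upper unit, is the ketone that supplies lower C4 and C3 unmasked, exactly at the brominated carbon.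

Step 14
Reactants: 18 1-{2,3,4-tris(benzyloxy)-5-[(2R,3R,4R)-3,7,8-tris(benzyloxy)-2-[3,4-bis(benzyloxy)phenyl]chroman-4-yl]phenyl}ethan-1-one
Product: 19 1-{3,4-bis(benzyloxy)-2-hydroxy-5-[(2R,3R,4R)-3,7,8-tris(benzyloxy)-2-[3,4-bis(benzyloxy)phenyl]chroman-4-yl]phenyl}ethan-1-one
Conditions: BCl3 (1.1 equiv), CH2Cl2, −78 °C; MeOH
Reagents that add atoms: none
Why: Chelation-directed ether cleavage: boron held between the ketone oxygen and the one ortho benzyloxy group delivers chloride to that benzyl carbon only, which frees the phenol that becomes lower O1.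

Step 15
Reactants: 19 1-{3,4-bis(benzyloxy)-2-hydroxy-5-[(2R,3R,4R)-3,7,8-tris(benzyloxy)-2-[3,4-bis(benzyloxy)phenyl]chroman-4-yl]phenyl}ethan-1-one; 20 4-(benzyloxy)benzaldehyde
Product: 22 7,8-bis(benzyloxy)-2-[4-(benzyloxy)phenyl]-3-hydroxy-6-[(2R,3R,4R)-3,7,8-tris(benzyloxy)-2-[3,4-bis(benzyloxy)phenyl]chroman-4-yl]-4H-chromen-4-one, via 2'-hydroxychalcone 21 (not isolated)
Conditions: KOH (aq.), EtOH/THF, rt; then H2O2 (30% aq.), 0 °C to rt
Reagents that add atoms: hydrogen peroxide, OO
Why: Claisen–Schmidt condensation followed in the same pot by Algar–Flynn–Oyamada oxidative cyclisation, which forms lower C2–C3, O1–C2 and the C3 hydroxyl; the position on the other side of the carbonyl (lower C5) is unsubstituted, the case that gives flavonol and not aurone, and the all-ether upper unit tolerates base and peroxide.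

Step 16
Reactants: 22 7,8-bis(benzyloxy)-2-[4-(benzyloxy)phenyl]-3-hydroxy-6-[(2R,3R,4R)-3,7,8-tris(benzyloxy)-2-[3,4-bis(benzyloxy)phenyl]chroman-4-yl]-4H-chromen-4-one
Product: 23 3,7,8-tris(benzyloxy)-2-[4-(benzyloxy)phenyl]-6-[(2R,3R,4R)-3,7,8-tris(benzyloxy)-2-[3,4-bis(benzyloxy)phenyl]chroman-4-yl]-4H-chromen-4-one
Conditions: BnBr, K2CO3, DMF, rt
Reagents that add atoms: benzyl bromide, BrCc1ccccc1
Why: Williamson etherification of the only free hydroxyl; it removes the acidic enol, which would otherwise sit as an unreactive flavonolate under the basic hydrogenation.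

Step 17
Reactants: 23 3,7,8-tris(benzyloxy)-2-[4-(benzyloxy)phenyl]-6-[(2R,3R,4R)-3,7,8-tris(benzyloxy)-2-[3,4-bis(benzyloxy)phenyl]chroman-4-yl]-4H-chromen-4-one
Product: 24 (2R,3R,4R)-3,7,8-tris(benzyloxy)-2-[4-(benzyloxy)phenyl]-6-[(2R,3R,4R)-3,7,8-tris(benzyloxy)-2-[3,4-bis(benzyloxy)phenyl]chroman-4-yl]chroman-4-ol
Conditions: [Ru(cod)(2-methylallyl)2] (cat.), 1,3-bis[(R)-1-(naphthalen-1-yl)ethyl]-4,5-dihydroimidazolium tetrafluoroborate (cat.), KOt-Bu (cat.), H2 (100 bar), toluene, 40 °C
Reagents that add atoms: none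
Why: Proposed new method: the chiral ruthenium–carbene hydride should add hydrogen across C2=C3 of the 3-alkoxyflavone on the face chosen by the ligand and then reduce C4=O from the same face while the substrate stays bound, so that all hydrogens arrive syn and the 2,3-cis-3,4-cis triad (2R,3R,4R) is set by the catalyst, independent of the remote upper unit; the closest known reaction is the ruthenium–N-heterocyclic carbene-catalysed asymmetric hydrogenation of flavones and chromones to cis-flavan-4-ols, and the all-cis outcome itself is known from heterogeneous hydrogenation of flavonol ethers; new here is the tetrasubstituted, 3-oxygenated double bond.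

Step 18
Reactants: 24 (2R,3R,4R)-3,7,8-tris(benzyloxy)-2-[4-(benzyloxy)phenyl]-6-[(2R,3R,4R)-3,7,8-tris(benzyloxy)-2-[3,4-bis(benzyloxy)phenyl]chroman-4-yl]chroman-4-ol
Product: 25 (2R,3R,4R)-2-(4-hydroxyphenyl)-6-[(2R,3R,4S)-2-(3,4-dihydroxyphenyl)-3,7,8-trihydroxychroman-4-yl]chromane-3,4,7,8-tetrol
Conditions: H2 (1 atm), Pd(OH)2/C, THF/MeOH, rt
Reagents that add atoms: none
Why: Hydrogenolysis of nine benzyl ethers under neutral conditions; aryl and alkyl benzyl ethers cleave faster than the secondary benzylic C4–OH and no acid is present, so the 3,4-diol and the interflavanyl bond should survive; the descriptor of upper C4 changes from R to S only because the CIP priorities change when the benzyl groups leave.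

Compound list

1 | 2,3,4-trimethoxybenzaldehyde | COc1ccc(C=O)c(OC)c1OC | starting material
2 | 5-bromo-2,3,4-trimethoxybenzaldehyde | COc1c(Br)cc(C=O)c(OC)c1OC | intermediate
3 | 1-(2,3-dimethoxyphenyl)ethan-1-one (2',3'-dimethoxyacetophenone) | CC(=O)c1cccc(OC)c1OC | starting material
4 | (E)-3-(5-bromo-2,3,4-trimethoxyphenyl)-1-(2,3-dimethoxyphenyl)prop-2-en-1-one | COc1cccc(C(=O)/C=C/c2cc(Br)c(OC)c(OC)c2OC)c1OC | intermediate
5 | rac-3-(5-bromo-2,3,4-trimethoxyphenyl)-6,7-dimethoxy-2,3-dihydro-1H-inden-1-one | COc1ccc2C(CC(=O)c2c1OC)c1cc(Br)c(OC)c(OC)c1OC | intermediate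
6 | rac-3-(5-bromo-2,3,4-trihydroxyphenyl)-6,7-dihydroxy-2,3-dihydro-1H-inden-1-one | Oc1ccc2C(CC(=O)c2c1O)c1cc(Br)c(O)c(O)c1O | intermediate
7 | rac-6,7-bis(benzyloxy)-3-[2,3,4-tris(benzyloxy)-5-bromophenyl]-2,3-dihydro-1H-inden-1-one | O=C1CC(c2cc(Br)c(OCc3ccccc3)c(OCc3ccccc3)c2OCc2ccccc2)c2ccc(OCc3ccccc3)c(OCc3ccccc3)c12 | intermediate
8 | rac-trans-6,7-bis(benzyloxy)-3-[2,3,4-tris(benzyloxy)-5-bromophenyl]-2-(phenylselanyl)-2,3-dihydro-1H-inden-1-one | O=C1C([Se]c2ccccc2)C(c2cc(Br)c(OCc3ccccc3)c(OCc3ccccc3)c2OCc2ccccc2)c2ccc(OCc3ccccc3)c(OCc3ccccc3)c12 | intermediate (not isolated)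
9 | 6,7-bis(benzyloxy)-3-[2,3,4-tris(benzyloxy)-5-bromophenyl]-1H-inden-1-one | O=C1C=C(c2cc(Br)c(OCc3ccccc3)c(OCc3ccccc3)c2OCc2ccccc2)c2ccc(OCc3ccccc3)c(OCc3ccccc3)c12 | intermediate
10 | (3R)-6,7-bis(benzyloxy)-3-[2,3,4-tris(benzyloxy)-5-bromophenyl]-2,3-dihydro-1H-inden-1-one | c1ccccc1COc1c(OCc2ccccc2)c(OCc2ccccc2)c(Br)cc1[C@@H]1CC(=O)c2c(OCc3ccccc3)c(OCc3ccccc3)ccc21 | intermediate
11 | (4R)-7,8-bis(benzyloxy)-4-[2,3,4-tris(benzyloxy)-5-bromophenyl]-3,4-dihydro-2H-chromen-2-one (same spatial arrangement at C4 as in 25) | c1ccccc1COc1c(OCc2ccccc2)c(OCc2ccccc2)c(Br)cc1[C@@H]1CC(=O)Oc2c(OCc3ccccc3)c(OCc3ccccc3)ccc21 | intermediate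
12 | (3R,4R)-7,8-bis(benzyloxy)-4-[2,3,4-tris(benzyloxy)-5-bromophenyl]-3-hydroxy-3,4-dihydro-2H-chromen-2-one (3,4-trans) | c1ccccc1COc1c(OCc2ccccc2)c(OCc2ccccc2)c(Br)cc1[C@@H]1[C@@H](O)C(=O)Oc2c(OCc3ccccc3)c(OCc3ccccc3)ccc21 | intermediate
13 | (3R,4R)-3,7,8-tris(benzyloxy)-4-[2,3,4-tris(benzyloxy)-5-bromophenyl]-3,4-dihydro-2H-chromen-2-one | c1ccccc1COc1c(OCc2ccccc2)c(OCc2ccccc2)c(Br)cc1[C@@H]1[C@@H](OCc2ccccc2)C(=O)Oc2c(OCc3ccccc3)c(OCc3ccccc3)ccc21 | intermediate
14 | (3R,4R)-3,7,8-tris(benzyloxy)-4-[2,3,4-tris(benzyloxy)-5-bromophenyl]chroman-2-ol (both C2 anomers) | c1ccccc1COc1c(OCc2ccccc2)c(OCc2ccccc2)c(Br)cc1[C@@H]1[C@@H](OCc2ccccc2)C(O)Oc2c(OCc3ccccc3)c(OCc3ccccc3)ccc21 | intermediate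
15 | 1,2-bis(benzyloxy)benzene | c1ccccc1COc1ccccc1OCc1ccccc1 | starting material
16 | (2R,3R,4R)-3,7,8-tris(benzyloxy)-2-[3,4-bis(benzyloxy)phenyl]-4-[2,3,4-tris(benzyloxy)-5-bromophenyl]chromane (2,3-cis, 3,4-trans) | c1ccccc1COc1c(OCc2ccccc2)c(OCc2ccccc2)c(Br)cc1[C@@H]1[C@@H](OCc2ccccc2)[C@@H](c2ccc(OCc3ccccc3)c(OCc3ccccc3)c2)Oc2c(OCc3ccccc3)c(OCc3ccccc3)ccc21 | intermediate
17 | (2R,3R,4R)-3,7,8-tris(benzyloxy)-2-[3,4-bis(benzyloxy)phenyl]-4-[2,3,4-tris(benzyloxy)-5-(1-ethoxyvinyl)phenyl]chromane | c1ccccc1COc1c(OCc2ccccc2)c(OCc2ccccc2)c(C(=C)OCC)cc1[C@@H]1[C@@H](OCc2ccccc2)[C@@H](c2ccc(OCc3ccccc3)c(OCc3ccccc3)c2)Oc2c(OCc3ccccc3)c(OCc3ccccc3)ccc21 | intermediate (not isolated)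
18 | 1-{2,3,4-tris(benzyloxy)-5-[(2R,3R,4R)-3,7,8-tris(benzyloxy)-2-[3,4-bis(benzyloxy)phenyl]chroman-4-yl]phenyl}ethan-1-one | c1ccccc1COc1c(OCc2ccccc2)c(OCc2ccccc2)c(C(C)=O)cc1[C@@H]1[C@@H](OCc2ccccc2)[C@@H](c2ccc(OCc3ccccc3)c(OCc3ccccc3)c2)Oc2c(OCc3ccccc3)c(OCc3ccccc3)ccc21 | intermediate
19 | 1-{3,4-bis(benzyloxy)-2-hydroxy-5-[(2R,3R,4R)-3,7,8-tris(benzyloxy)-2-[3,4-bis(benzyloxy)phenyl]chroman-4-yl]phenyl}ethan-1-one | c1ccccc1COc1c(OCc2ccccc2)c(O)c(C(C)=O)cc1[C@@H]1[C@@H](OCc2ccccc2)[C@@H](c2ccc(OCc3ccccc3)c(OCc3ccccc3)c2)Oc2c(OCc3ccccc3)c(OCc3ccccc3)ccc21 | intermediate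
20 | 4-(benzyloxy)benzaldehyde | O=Cc1ccc(OCc2ccccc2)cc1 | starting material
21 | (E)-1-{3,4-bis(benzyloxy)-2-hydroxy-5-[(2R,3R,4R)-3,7,8-tris(benzyloxy)-2-[3,4-bis(benzyloxy)phenyl]chroman-4-yl]phenyl}-3-[4-(benzyloxy)phenyl]prop-2-en-1-one | c1ccccc1COc1c(OCc2ccccc2)c(O)c(C(=O)/C=C/c2ccc(OCc3ccccc3)cc2)cc1[C@@H]1[C@@H](OCc2ccccc2)[C@@H](c2ccc(OCc3ccccc3)c(OCc3ccccc3)c2)Oc2c(OCc3ccccc3)c(OCc3ccccc3)ccc21 | intermediate (not isolated)
22 | 7,8-bis(benzyloxy)-2-[4-(benzyloxy)phenyl]-3-hydroxy-6-[(2R,3R,4R)-3,7,8-tris(benzyloxy)-2-[3,4-bis(benzyloxy)phenyl]chroman-4-yl]-4H-chromen-4-one | O=c1c(O)c(-c2ccc(OCc3ccccc3)cc2)oc2c(OCc3ccccc3)c(OCc3ccccc3)c([C@H]3c4ccc(OCc5ccccc5)c(OCc5ccccc5)c4O[C@H](c4ccc(OCc5ccccc5)c(OCc5ccccc5)c4)[C@@H]3OCc3ccccc3)cc12 | intermediate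
23 | 3,7,8-tris(benzyloxy)-2-[4-(benzyloxy)phenyl]-6-[(2R,3R,4R)-3,7,8-tris(benzyloxy)-2-[3,4-bis(benzyloxy)phenyl]chroman-4-yl]-4H-chromen-4-one | O=c1c(OCc2ccccc2)c(-c2ccc(OCc3ccccc3)cc2)oc2c(OCc3ccccc3)c(OCc3ccccc3)c([C@H]3c4ccc(OCc5ccccc5)c(OCc5ccccc5)c4O[C@H](c4ccc(OCc5ccccc5)c(OCc5ccccc5)c4)[C@@H]3OCc3ccccc3)cc12 | intermediate
24 | (2R,3R,4R)-3,7,8-tris(benzyloxy)-2-[4-(benzyloxy)phenyl]-6-[(2R,3R,4R)-3,7,8-tris(benzyloxy)-2-[3,4-bis(benzyloxy)phenyl]chroman-4-yl]chroman-4-ol (lower ring C all-cis) | c1ccccc1COc1ccc([C@H]2Oc3c(cc([C@H]4c5ccc(OCc6ccccc6)c(OCc6ccccc6)c5O[C@H](c5ccc(OCc6ccccc6)c(OCc6ccccc6)c5)[C@@H]4OCc4ccccc4)c(OCc4ccccc4)c3OCc3ccccc3)[C@@H](O)[C@H]2OCc2ccccc2)cc1 | intermediate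
25 | (2R,3R,4R)-2-(4-hydroxyphenyl)-6-[(2R,3R,4S)-2-(3,4-dihydroxyphenyl)-3,7,8-trihydroxychroman-4-yl]chromane-3,4,7,8-tetrol | Oc1ccc([C@H]2Oc3c(cc([C@H]4c5ccc(O)c(O)c5O[C@H](c5ccc(O)c(O)c5)[C@@H]4O)c(O)c3O)[C@@H](O)[C@H]2O)cc1 | target

Step count and risks

Total: 18 steps. Longest linear sequence: 18 steps (1 to 25); compounds 3, 15 and 20 enter as bought materials.

Step 17 (proposed method). The tetrasubstituted, oxygen-bearing double bond may not take up hydrogen. Face discrimination may be poor. The half-reduced ketone may also leave the metal, after which C3 epimerises before the carbonyl is reduced. The fallback uses known chemistry and sets out from 23. Hydrogenolysis (H2, Pd/C, THF/MeOH) would give the free flavonol F1. Hydrogenation over Raney Ni in ethanol, the classical syn reduction of flavonols to 2,3-cis-3,4-cis-flavan-3,4-diols, would then give 25 together with its lower-unit diastereomer F2. The two would be separated by reversed-phase chromatography, at the cost of half the material. The route is rejoined at 25.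

Step 8 (key step). Peracid addition to a carbonyl that is donor-substituted and flanked by the C7 benzyloxy group may be slow. Oxidation of the trialkoxyphenyl ring or acid-induced loss of benzyl groups could then compete. The fallback moves the aryl shift to the alcohol oxidation level and sets out from 10. NaBH4 would give the indanol F3. H2O2 with a trace of acid would convert it, through the benzylic cation, into the hydroperoxide F4. Hock rearrangement (BF3·OEt2, CH2Cl2, low temperature) would move the same ring A carbon to oxygen and give the lactol F5. Oxidation with Ag2CO3 on Celite returns to 11.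

Step 12. The arene may attack the wrong face and give the 2,3-trans epimer. The product may equilibrate to that more stable epimer by reopening of the benzylic O1–C2 bond under the Lewis acid. The cation may also be captured within the molecule by the free position of the C4 aryl ring. The fallback builds C2 in the open chain and sets out from 13. MeNH(OMe)·HCl with AlMe3 would open the lactone to the N-methoxy-N-methylamide F6. Excess 3,4-bis(benzyloxy)phenylmagnesium bromide would give the ketone F7. Chelation-controlled reduction with Zn(BH4)2 would give the 1,2-anti alcohol F8. Mitsunobu cyclisation (PPh3, diisopropyl azodicarboxylate) with inversion at the carbinol carbon would close ring C to the 2,3-cis product. The route is rejoined at 16.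

Step 18. Once the phenols are free, the benzylic C4–O bond of the lower unit may be hydrogenolysed, or the two secondary benzyl ethers may cleave incompletely. The fallback takes palladium out of the last stages and sets out from 23. Hydrogenolysis would give the free flavonol F1 (as in the fallback to step 17). Ac2O in pyridine would give the nonaacetate F9. Hydrogenation with the preformed catalyst of step 17 would give the acetylated all-cis carbinol F10. Degassed K2CO3 in MeOH at 0 °C would then release 25.

Step 7. Hydride transfer to a β-carbon that carries an aryl group encumbered on both ortho sides may be slow or poorly face-selective, and 1,2-reduction may compete. The fallback sets out from 9. Corey–Bakshi–Shibata reduction (Me-substituted oxazaborolidine, BH3·SMe2) would give the (1S)-indenol F11. A base-mediated suprafacial 1,3-hydrogen shift (1,4-diazabicyclo[2.2.2]octane, THF) would carry the configuration from C1 to C3. The route is rejoined at 10.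

## Further compounds

F1 | step 17 | 3,7,8-trihydroxy-2-(4-hydroxyphenyl)-6-[(2R,3R,4S)-2-(3,4-dihydroxyphenyl)-3,7,8-trihydroxychroman-4-yl]-4H-chromen-4-one | O=c1c(O)c(-c2ccc(O)cc2)oc2c(O)c(O)c([C@H]3c4ccc(O)c(O)c4O[C@H](c4ccc(O)c(O)c4)[C@@H]3O)cc12
F2 | step 17 | (2S,3S,4S)-2-(4-hydroxyphenyl)-6-[(2R,3R,4S)-2-(3,4-dihydroxyphenyl)-3,7,8-trihydroxychroman-4-yl]chromane-3,4,7,8-tetrol | Oc1ccc([C@@H]2Oc3c(cc([C@H]4c5ccc(O)c(O)c5O[C@H](c5ccc(O)c(O)c5)[C@@H]4O)c(O)c3O)[C@H](O)[C@@H]2O)cc1
F3 | step 8 | (3R)-6,7-bis(benzyloxy)-3-[2,3,4-tris(benzyloxy)-5-bromophenyl]-2,3-dihydro-1H-inden-1-ol (C1 epimers) | OC1C[C@@H](c2cc(Br)c(OCc3ccccc3)c(OCc3ccccc3)c2OCc2ccccc2)c2ccc(OCc3ccccc3)c(OCc3ccccc3)c12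
F4 | step 8 | (3R)-6,7-bis(benzyloxy)-3-[2,3,4-tris(benzyloxy)-5-bromophenyl]-1-hydroperoxy-2,3-dihydro-1H-indene (C1 epimers) | OOC1C[C@@H](c2cc(Br)c(OCc3ccccc3)c(OCc3ccccc3)c2OCc2ccccc2)c2ccc(OCc3ccccc3)c(OCc3ccccc3)c12
F5 | step 8 | (4R)-7,8-bis(benzyloxy)-4-[2,3,4-tris(benzyloxy)-5-bromophenyl]chroman-2-ol (both anomers) | OC1C[C@@H](c2cc(Br)c(OCc3ccccc3)c(OCc3ccccc3)c2OCc2ccccc2)c2ccc(OCc3ccccc3)c(OCc3ccccc3)c2O1
F6 | step 12 | (2R,3R)-2-(benzyloxy)-3-[3,4-bis(benzyloxy)-2-hydroxyphenyl]-3-[2,3,4-tris(benzyloxy)-5-bromophenyl]-N-methoxy-N-methylpropanamide | c1ccccc1COc1c(OCc2ccccc2)c(OCc2ccccc2)c(Br)cc1[C@H]([C@@H](OCc1ccccc1)C(=O)N(C)OC)c1ccc(OCc2ccccc2)c(OCc2ccccc2)c1O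
F7 | step 12 | (2R,3R)-2-(benzyloxy)-3-[3,4-bis(benzyloxy)-2-hydroxyphenyl]-1-[3,4-bis(benzyloxy)phenyl]-3-[2,3,4-tris(benzyloxy)-5-bromophenyl]propan-1-one | c1ccccc1COc1c(OCc2ccccc2)c(OCc2ccccc2)c(Br)cc1[C@H]([C@@H](OCc1ccccc1)C(=O)c1ccc(OCc2ccccc2)c(OCc2ccccc2)c1)c1ccc(OCc2ccccc2)c(OCc2ccccc2)c1O
F8 | step 12 | (1S,2R,3R)-2-(benzyloxy)-3-[3,4-bis(benzyloxy)-2-hydroxyphenyl]-1-[3,4-bis(benzyloxy)phenyl]-3-[2,3,4-tris(benzyloxy)-5-bromophenyl]propan-1-ol (1,2-anti) | c1ccccc1COc1c(OCc2ccccc2)c(OCc2ccccc2)c(Br)cc1[C@H]([C@@H](OCc1ccccc1)[C@@H](O)c1ccc(OCc2ccccc2)c(OCc2ccccc2)c1)c1ccc(OCc2ccccc2)c(OCc2ccccc2)c1O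
F9 | step 18 | nona-O-acetyl derivative of F1 (all nine hydroxyls acetylated) | O=c1c(OC(C)=O)c(-c2ccc(OC(C)=O)cc2)oc2c(OC(C)=O)c(OC(C)=O)c([C@H]3c4ccc(OC(C)=O)c(OC(C)=O)c4O[C@H](c4ccc(OC(C)=O)c(OC(C)=O)c4)[C@@H]3OC(C)=O)cc12
F10 | step 18 | nona-O-acetyl derivative of 25 with the lower 4-hydroxyl free (lower ring C all-cis) | CC(=O)Oc1ccc([C@H]2Oc3c(cc([C@H]4c5ccc(OC(C)=O)c(OC(C)=O)c5O[C@H](c5ccc(OC(C)=O)c(OC(C)=O)c5)[C@@H]4OC(C)=O)c(OC(C)=O)c3OC(C)=O)[C@@H](O)[C@H]2OC(C)=O)cc1
F11 | step 7 | (1S)-6,7-bis(benzyloxy)-3-[2,3,4-tris(benzyloxy)-5-bromophenyl]-1H-inden-1-ol | O[C@H]1C=C(c2cc(Br)c(OCc3ccccc3)c(OCc3ccccc3)c2OCc2ccccc2)c2ccc(OCc3ccccc3)c(OCc3ccccc3)c12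
A1 | alternative 1 | tethered diyne: 1-[4-(benzyloxy)phenyl]-2,3-bis(tert-butyldimethylsilyloxy)pent-4-yn-1-yl (pinacolboryl)ethynyl ether (configuration as in the SMILES) | c1ccccc1COc1ccc(cc1)[C@H]([C@H](O[Si](C)(C)C(C)(C)C)[C@H](O[Si](C)(C)C(C)(C)C)C#C)OC#CB1OC(C)(C)C(C)(C)O1
A2 | alternative 1 | upper unit with a (triisopropylsilyloxy)ethynyl group on C4: 3,7,8-tris(benzyloxy)-2-[3,4-bis(benzyloxy)phenyl]-4-[(triisopropylsilyloxy)ethynyl]chromane (configuration as in the SMILES) | CC(C)[Si](C(C)C)(C(C)C)OC#C[C@H]1c2ccc(OCc3ccccc3)c(OCc3ccccc3)c2O[C@H](c2ccc(OCc3ccccc3)c(OCc3ccccc3)c2)[C@@H]1OCc1ccccc1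
A3 | alternative 1 | protected dimer with a pinacolboryl group on lower C8 and a triisopropylsilyloxy group on lower C7 | c1ccccc1COc1ccc([C@H]2Oc3c(cc([C@H]4c5ccc(OCc6ccccc6)c(OCc6ccccc6)c5O[C@H](c5ccc(OCc6ccccc6)c(OCc6ccccc6)c5)[C@@H]4OCc4ccccc4)c(O[Si](C(C)C)(C(C)C)C(C)C)c3B3OC(C)(C)C(C)(C)O3)[C@@H](O[Si](C)(C)C(C)(C)C)[C@H]2O[Si](C)(C)C(C)(C)C)cc1
A4 | alternative 2 | free 2',3',4',4-tetrahydroxychalcone carrying the unprotected upper unit on C5' | O=C(/C=C/c1ccc(O)cc1)c1cc([C@H]2c3ccc(O)c(O)c3O[C@H](c3ccc(O)c(O)c3)[C@@H]2O)c(O)c(O)c1O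
A5 | alternative 2 | (2S)-7,8-dihydroxy-2-(4-hydroxyphenyl)chroman-4-one carrying the upper unit on C6 | O=C1C[C@@H](c2ccc(O)cc2)Oc2c(O)c(O)c([C@H]4c5ccc(O)c(O)c5O[C@H](c5ccc(O)c(O)c5)[C@@H]4O)cc21
A6 | alternative 3 | rac-2,3-bis(benzyloxy)-6-{[2,3,4-tris(benzyloxy)phenyl](4-methylphenylsulfonyl)methyl}phenol | Cc1ccc(cc1)S(=O)(=O)C(c1ccc(OCc2ccccc2)c(OCc2ccccc2)c1O)c1ccc(OCc2ccccc2)c(OCc2ccccc2)c1OCc1ccccc1
A7 | alternative 3 | 2-(benzyloxy)acetaldehyde | O=CCOCc1ccccc1
A8 | alternative 3 | (3R,4S)-3,7,8-tris(benzyloxy)-4-[2,3,4-tris(benzyloxy)phenyl]chroman-2-ol (3,4-trans, both C2 anomers) | c1ccccc1COc1c(OCc2ccccc2)c(OCc2ccccc2)ccc1[C@H]1c2ccc(OCc3ccccc3)c(OCc3ccccc3)c2OC(O)[C@@H]1OCc1ccccc1
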